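**Retrosynthetic overview**

1. Feature: in ring A the quaternary carbon C8 carries the lavandulyl CH two bonds away (C8–CH2–CH), and the isopropenyl carbon on that CH can be a carbonyl. Closed onto the oxygen of the neighbouring ring carbon C7 (the later ketone), the six atoms C8, CH2, CH, C(=O), O7 and C7 form a temporary δ-enol-lactone (ring C).
2. Key disconnection: ring C is cut at C8–CH2 and at O7–C(=O), giving the aromatic 8-prenyl-5,7-dihydroxychromanone 16 and 2-prenylacryloyl chloride 23. The forward step dearomatises ring A and sets C8 and the CH centre.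
3. The lactone is then opened to a Weinreb amide and its carbonyl carbon becomes the isopropenyl carbon (MeMgBr, then methylenation). The CH2OTBS end of the C6 side chain is oxidised to CO2H last.
4. 16 comes from phloroglucinol: tigloyl ketone, asymmetric oxa-Michael closure of the pyranone ring B, prenyl placed at C8 by a 5-O-prenyl para-Claisen–Cope shift, then the C6 benzylic centre by iminium-catalysed Friedel–Crafts addition to cinnamaldehyde.
5. Ring order: ring A (from phloroglucinol) → ring B (step 2) → ring C (closed in step 14, opened in step 15).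

Key step: step 14

Numbering: chroman-4-one numbering (O1, C2, C3, C4=O, C4a, C5–C8, C8a) is kept for all compounds, including the dearomatised ones. "Prenyl" is 3-methylbut-2-en-1-yl.

Assumption: the absolute sense of the catalyst-controlled steps 2 and 8 is taken from the usual open-face models of (−)-quinine and the (S)-diarylprolinol silyl ether; if a model proves inverted, the antipodal (for quinine the pseudo-enantiomeric) catalyst is used. In step 14, whichever enantiomer of HyperBTM gives 25 (C8 S, lactone CH R) is meant.

**Route**

Step 1
Reactants: 1 phloroglucinol; 2 tigloyl chloride ((E)-2-methylbut-2-enoyl chloride)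
Product: 3 (E)-2-methyl-1-(2,4,6-trihydroxyphenyl)but-2-en-1-one
Conditions: AlCl3 (3 equiv), PhNO2/CH2Cl2, 0 °C, short reaction time; cold aq. HCl work-up
Reagents that add atoms: none
Why: Friedel–Crafts C-acylation of the symmetric triphenol, whose three ring positions are equivalent so only one mono-acyl product can form, run cold and briefly so that acid-mediated (racemic) ring closure of the tigloyl ketone stays minor and is removed by chromatography.

Step 2
Reactants: 3 tigloyl ketone
Product: 4 (2R,3S)-5,7-dihydroxy-2,3-dimethylchroman-4-one (mainly cis)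
Conditions: (−)-quinine (20 mol%), PhCl/THF, rt
Reagents that add atoms: none
Why: quinine-catalysed intramolecular oxa-Michael addition (6-endo-trig) of one of the two equivalent ortho-phenols to the tigloyl enone, a reaction known for o-tigloylphenols, in which the alkaloid acts as chiral general base and sets the O–CH centre C2 as R while kinetic protonation gives mainly the cis C3 methyl.

Step 3
Reactants: 4 cis-chromanone
Product: 5 (2R,3R)-5,7-dihydroxy-2,3-dimethylchroman-4-one (trans)
Conditions: MgI2 (1.5 equiv), THF, rt → 40 °C
Reagents that add atoms: none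
Why: MgI2-assisted epimerisation through the magnesium-chelated enol of the 5-hydroxy-4-ketone should move C3 to the thermodynamically preferred trans arrangement (both methyl groups pseudo-equatorial) without opening ring B, so C2 stays R.

Step 4
Reactants: 5 trans-chromanone
Product: 6 (2R,3R)-7-acetoxy-5-hydroxy-2,3-dimethylchroman-4-one
Conditions: Ac2O (1.05 equiv), pyridine, CH2Cl2, 0 °C
Reagents that add atoms: acetic anhydride, CC(=O)OC(C)=O
Why: chemoselective O-acetylation, since the 5-OH is held in a hydrogen bond to the C4 carbonyl and only the free, more acidic 7-OH reacts with one equivalent of anhydride.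

Step 5
Reactants: 6 7-acetate; 7 prenyl alcohol (3-methylbut-2-en-1-ol)
Product: 8 (2R,3R)-7-acetoxy-2,3-dimethyl-5-(3-methylbut-2-en-1-yloxy)chroman-4-one
Conditions: PPh3, DIAD, THF, 0 °C → rt
Reagents that add atoms: none
Why: Mitsunobu etherification of the chelated 5-OH with a primary allylic alcohol (SN2 at CH2, so the prenyl unit is attached unrearranged) under neutral conditions that leave the aryl acetate and C2/C3 untouched.

Step 6
Reactants: 8 5-O-prenyl ether
Product: 11 (2R,3R)-7-acetoxy-5-hydroxy-2,3-dimethyl-8-prenylchroman-4-one, via Claisen dienone 9 (not isolated), via Cope dienone 10 (not isolated)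
Conditions: Eu(fod)3 (10 mol%), CHCl3, 60 °C, sealed tube
Reagents that add atoms: none
Why: Eu(fod)3-catalysed tandem Claisen–Cope (para-Claisen) rearrangement, in which the [3,3] shift to C6 (the only free ortho position) gives the 1,1-dimethylallyl dienone, a second [3,3] shift carries the chain to C8 with the normal prenyl terminus and enolisation restores the arene, so the prenyl group is placed at C8 without ambiguity and no stereocentre is formed.

Step 7
Reactants: 11 8-prenyl 7-acetate
Product: 12 (2R,3R)-5,7-dihydroxy-2,3-dimethyl-8-prenylchroman-4-one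
Conditions: K2CO3 (0.2 equiv), MeOH, 0 °C → rt
Reagents that add atoms: none
Why: base-catalysed methanolysis (transesterification) of the aryl acetate of an acidic phenol, fast under conditions too mild to open ring B, the trans-dimethyl arrangement being the thermodynamic one.

Step 8
Reactants: 12 8-prenylchromanone; 13 (E)-cinnamaldehyde
Product: 15 (2R,3R)-5,7-dihydroxy-6-[(1S)-3-hydroxy-1-phenylpropyl]-2,3-dimethyl-8-prenylchroman-4-one, via lactol 14 (not isolated)
Conditions: (S)-2-[diphenyl(trimethylsilyloxy)methyl]pyrrolidine (20 mol%), PhCO2H (20 mol%), CHCl3, 0 °C → rt; then MeOH, NaBH4, 0 °C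
Reagents that add atoms: none
Why: organocatalytic Friedel–Crafts-type conjugate addition of the electron-rich phenol to the iminium ion of cinnamaldehyde with hemiacetalisation, followed by borohydride reduction of the lactol in the same flask, where C6 is the only unsubstituted ring carbon, the silyloxydiphenylmethyl group shields the Re face of the β-carbon of the E,s-trans iminium ion so that Si-face attack gives the (S) benzylic centre, and the cold borohydride leaves the chelated, phenoxide-deactivated C4 ketone alone.

Step 9
Reactants: 15 diol
Product: 16 (2R,3R)-6-[(1S)-3-(tert-butyldimethylsilyloxy)-1-phenylpropyl]-5,7-dihydroxy-2,3-dimethyl-8-prenylchroman-4-one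
Conditions: TBSCl (1.1 equiv), imidazole, DMF, 0 °C
Reagents that add atoms: tert-butyldimethylsilyl chloride, CC(C)(C)[Si](C)(C)Cl
Why: silyl ether formation at the unhindered primary alcohol, both phenols being flanked by two ortho substituents (the 5-OH is also chelated) and therefore inert to TBSCl/imidazole at 0 °C.

Step 10
Reactants: 17 diethyl malonate (1.5 equiv); 18 prenyl bromide
Product: 19 diethyl 2-(3-methylbut-2-en-1-yl)malonate
Conditions: NaOEt (1.0 equiv), EtOH, 0 → 60 °C
Reagents that add atoms: none
Why: malonic ester alkylation (SN2 of the sodium enolate at the primary allylic bromide), with excess malonate to suppress dialkylation.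

Step 11
Reactants: 19 prenylmalonate
Product: 20 2-(3-methylbut-2-en-1-yl)malonic acid
Conditions: KOH, EtOH/H2O, rt; then aq. HCl to pH 2, 0 °C
Reagents that add atoms: potassium hydroxide, [K+].[OH-]
Why: saponification of both esters, with cold acidification so that neither decarboxylation nor acid-induced reaction of the trisubstituted alkene sets in.

Step 12
Reactants: 20 prenylmalonic acid
Product: 22 5-methyl-2-methylidenehex-4-enoic acid, via Mannich base 21 (not isolated)
Conditions: (CH2O)n, Et2NH, EtOAc, reflux
Reagents that add atoms: formaldehyde (as paraformaldehyde), C=O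
Why: Mannich reaction of the monosubstituted malonic acid with formaldehyde and diethylamine followed by decarboxylative elimination of the amine, the classical entry to 2-substituted acrylic acids.

Step 13
Reactants: 22 2-prenylacrylic acid
Product: 23 5-methyl-2-methylidenehex-4-enoyl chloride
Conditions: 1-chloro-N,N,2-trimethylprop-1-en-1-amine (1.1 equiv), CH2Cl2, 0 °C → rt; used as a solution
Reagents that add atoms: 1-chloro-N,N,2-trimethylprop-1-en-1-amine, CC(C)=C(Cl)N(C)C
Why: neutral conversion of the acid into its chloride with an α-chloroenamine, which avoids free HCl that could add to the trisubstituted alkene or to the acrylate.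

Step 14
Reactants: 16 aromatic prenylchromanone; 23 2-prenylacryloyl chloride
Product: 25 tricyclic enol lactone (ring A dearomatised at C8, configuration S, C8 bearing prenyl; δ-lactone O7–C(=O)–CH(prenyl)–CH2–C8 with the CH centre R; C5 ketone; side chain and ring B as in 16), via acyl isothiouronium chloride 24 (not isolated)
Conditions: the appropriate enantiomer of cis-3-isopropyl-2-phenyl-3,4-dihydro-2H-benzo[4,5]thiazolo[3,2-a]pyrimidine (HyperBTM, 20 mol%), iPr2NEt (2.5 equiv), CH2Cl2, −40 °C → rt, slow addition of 23
Reagents that add atoms: none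
Why: Proposed new method: N-acylation of the isothiourea by 23 gives the α,β-unsaturated acyl isothiouronium ion 24 (carbonyl oxygen held syn to sulfur), the 7-phenoxide of 16 adds through C8 to its unsubstituted CH2 terminus with dearomatisation of ring A, the catalyst-bound ammonium enolate is protonated at the future lavandulyl CH, and the C7 enol oxygen then displaces the catalyst at the acyl carbon. The closest known reaction types are the isothiourea-catalysed Michael addition–lactonisation of α,β-unsaturated acyl ammonium ions with 1,3-dicarbonyl compounds and naphthols and the base-mediated dearomative annulation of acylphloroglucinols with 2-substituted acrylates; a fully substituted arene carbon as nucleophile combined with an α-branched acryloyl ammonium ion has not been shown. Ring C (O7, C7, C8, CH2, CH, C=O) closes by 6-exo-trig acyl substitution, which also turns the catalyst over and blocks retro-Michael rearomatisation. C8 (S) is set in the C–C bond formation, where the arene has to stack on the face of the acyl ammonium ion left open by the pseudo-axial phenyl group of the catalyst while O7 sits over the acyl carbon, and the CH centre (R) is set by protonation of the planar enolate from that same open face; the remote centres of 16 are expected to have little influence. The step needs attack at C8 and not at C6, which the substrate secures because C8 is ortho to O7, para to O5 and carries only a primary prenyl CH2 whereas C6 carries the branched benzylic chain; O-acylation of the acidic 7-OH is not fatal, since such an aryl ester is itself an acyl donor towards the catalyst.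

Step 15
Reactants: 25 enol lactone
Product: 26 Weinreb amide, (2R)-N-methoxy-N-methyl-2-prenyl-3-(ring A C8-yl)propanamide with ring A as the C7-keto/C5-enol dienone (C8 S)
Conditions: MeNH(OMe)·HCl (3 equiv), iPrMgCl (6 equiv), THF, −20 °C
Reagents that add atoms: N,O-dimethylhydroxylamine hydrochloride, Cl.CNOC
Why: aminolysis of the enol lactone, an activated vinylogous-anhydride-type acyl donor, by the magnesium amide of N,O-dimethylhydroxylamine, which cleaves the acyl–O7 bond, frees the C7/C5 enolised diketone, does not touch C8 and, being fast and cold, should not epimerise the adjacent CH.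

Step 16
Reactants: 26 Weinreb amide
Product: 27 methyl ketone (C8–CH2–CH(prenyl)–C(=O)CH3, CH centre R, C8 S)
Conditions: MeMgBr (4 equiv), THF, −78 → 0 °C; cold aq. NH4Cl
Reagents that add atoms: methylmagnesium bromide, C[Mg]Br
Why: Weinreb ketone synthesis, in which the first equivalent of Grignard reagent turns the acidic enol into its magnesium enolate (shielding the ring carbonyls) and the stable N-methoxy chelate prevents over-addition and enolisation, so the α-centre is retained.

Step 17
Reactants: 27 methyl ketone
Product: 28 lavandulyl compound as its TBS ether (isopropenyl on the CH centre, R; C8 S)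
Conditions: Zn, CH2Br2, TiCl4 (pre-formed reagent), CH2Cl2/THF, 0 °C → rt
Reagents that add atoms: dibromomethane, BrCBr
Why: Takai–Lombardo methylenation, whose non-basic zinc/titanium methylene reagent olefinates enolisable ketones without α-epimerisation and should leave the enolised, titanium-bound diketone and the vinylogous ester carbonyl of rings A and B alone.

Step 18
Reactants: 28 TBS ether
Product: 29 primary alcohol (C6 side chain CH(Ph)CH2CH2OH)
Conditions: HF·pyridine, pyridine, THF, 0 °C → rt
Reagents that add atoms: none
Why: fluoride cleavage of the primary silyl ether under pyridine-buffered conditions mild enough to avoid acid-induced cyclisation of the prenyl groups onto the enol oxygens.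

Step 19
Reactants: 29 alcohol
Product: 30 aldehyde (C6 side chain CH(Ph)CH2CHO; may rest partly as the cyclic hemiacetal with the C5 enol OH)
Conditions: Dess–Martin periodinane, NaHCO3, CH2Cl2, 0 °C
Reagents that add atoms: none
Why: Dess–Martin oxidation of the primary alcohol, fast at 0 °C under buffered conditions that tolerate the three alkenes and the substituted enolised diketone.

Step 20
Reactants: 30 aldehyde
Product: 31 target acid CNP0150579.1
Conditions: NaClO2, NaH2PO4, 2-methyl-2-butene (large excess), tBuOH/H2O, 0 °C → rt
Reagents that add atoms: sodium chlorite, [Na+].[O-]Cl=O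
Why: Pinnick (Lindgren–Kraus) oxidation of the aldehyde to the carboxylic acid, with excess 2-methyl-2-butene trapping the hypochlorous acid so that alkenes and enol are not chlorinated, and with no stereocentre involved.

**Compound list**

1 | phloroglucinol | Oc1cc(O)cc(O)c1 | starting material
2 | tigloyl chloride, (E)-2-methylbut-2-enoyl chloride | C/C=C(\C)C(=O)Cl | starting material
3 | (E)-2-methyl-1-(2,4,6-trihydroxyphenyl)but-2-en-1-one | C/C=C(\C)C(=O)c1c(O)cc(O)cc1O | intermediate
4 | (2R,3S)-5,7-dihydroxy-2,3-dimethylchroman-4-one (cis) | Oc1cc(O)c2c(c1)O[C@H](C)[C@H](C)C2=O | intermediate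
5 | (2R,3R)-5,7-dihydroxy-2,3-dimethylchroman-4-one (trans) | Oc1cc(O)c2c(c1)O[C@H](C)[C@@H](C)C2=O | intermediate
6 | (2R,3R)-7-acetoxy-5-hydroxy-2,3-dimethylchroman-4-one | CC(=O)Oc1cc(O)c2c(c1)O[C@H](C)[C@@H](C)C2=O | intermediate
7 | prenyl alcohol, 3-methylbut-2-en-1-ol | CC(C)=CCO | starting material
8 | (2R,3R)-7-acetoxy-2,3-dimethyl-5-(3-methylbut-2-en-1-yloxy)chroman-4-one | CC(=O)Oc1cc(OCC=C(C)C)c2c(c1)O[C@H](C)[C@@H](C)C2=O | intermediate
9 | Claisen dienone: 7-acetoxy-6-(2-methylbut-3-en-2-yl)-6H-chromene-4,5-dione form of 8 (2R,3R; C6 undefined) | C=CC(C)(C)C1C(=O)C2=C(C=C1OC(C)=O)O[C@H](C)[C@@H](C)C2=O | intermediate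
10 | Cope dienone: 7-acetoxy-8-prenyl-8H-chromene-4,5-dione keto tautomer of 11 (2R,3R; C8 undefined) | CC(C)=CCC1C(OC(C)=O)=CC(=O)C2=C1O[C@H](C)[C@@H](C)C2=O | intermediate
11 | (2R,3R)-7-acetoxy-5-hydroxy-2,3-dimethyl-8-prenylchroman-4-one | CC(=O)Oc1cc(O)c2c(c1CC=C(C)C)O[C@H](C)[C@@H](C)C2=O | intermediate
12 | (2R,3R)-5,7-dihydroxy-2,3-dimethyl-8-prenylchroman-4-one | CC(C)=CCc1c(O)cc(O)c2c1O[C@H](C)[C@@H](C)C2=O | intermediate
13 | (E)-cinnamaldehyde | O=C/C=C/c1ccccc1 | starting material
14 | lactol: cyclic hemiacetal of the (S)-3-aryl-3-phenylpropanal closed on O7 (anomer mixture) | CC(C)=CCc1c3OC(O)C[C@@H](c4ccccc4)c3c(O)c2c1O[C@H](C)[C@@H](C)C2=O | intermediate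
15 | (2R,3R)-5,7-dihydroxy-6-[(1S)-3-hydroxy-1-phenylpropyl]-2,3-dimethyl-8-prenylchroman-4-one | CC(C)=CCc1c(O)c([C@@H](CCO)c2ccccc2)c(O)c3c1O[C@H](C)[C@@H](C)C3=O | intermediate
16 | (2R,3R)-6-[(1S)-3-(tert-butyldimethylsilyloxy)-1-phenylpropyl]-5,7-dihydroxy-2,3-dimethyl-8-prenylchroman-4-one | CC(C)=CCc1c(O)c([C@@H](CCO[Si](C)(C)C(C)(C)C)c2ccccc2)c(O)c3c1O[C@H](C)[C@@H](C)C3=O | intermediate
17 | diethyl malonate | CCOC(=O)CC(=O)OCC | starting material
18 | prenyl bromide | CC(C)=CCBr | starting material
19 | diethyl 2-(3-methylbut-2-en-1-yl)malonate | CCOC(=O)C(CC=C(C)C)C(=O)OCC | intermediate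
20 | 2-(3-methylbut-2-en-1-yl)malonic acid | CC(C)=CCC(C(=O)O)C(=O)O | intermediate
21 | Mannich base, 2-[(diethylamino)methyl]-2-(3-methylbut-2-en-1-yl)malonic acid | CCN(CC)CC(CC=C(C)C)(C(=O)O)C(=O)O | intermediate
22 | 5-methyl-2-methylidenehex-4-enoic acid | C=C(CC=C(C)C)C(=O)O | intermediate
23 | 5-methyl-2-methylidenehex-4-enoyl chloride | C=C(CC=C(C)C)C(=O)Cl | intermediate
24 | N-(2-prenylacryloyl) isothiouronium chloride of HyperBTM (the structure does not show the hand of the catalyst) | CC(C)C1CN2c3ccccc3SC2=[N+](C(=O)C(=C)CC=C(C)C)C1c1ccccc1.[Cl-] | intermediate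
25 | tricyclic enol lactone (C8 S, lactone CH R, benzylic S, 2R,3R) | CC(C)=CC[C@@H]1C[C@]2(CC=C(C)C)C(OC1=O)=C([C@@H](CCO[Si](C)(C)C(C)(C)C)c3ccccc3)C(=O)C4=C2O[C@H](C)[C@@H](C)C4=O | intermediate
26 | Weinreb amide (CH R, C8 S) | CON(C)C(=O)[C@H](CC=C(C)C)C[C@]1(CC=C(C)C)C(=O)C([C@@H](CCO[Si](C)(C)C(C)(C)C)c2ccccc2)=C(O)C2=C1O[C@H](C)[C@@H](C)C2=O | intermediate
27 | methyl ketone (CH R, C8 S) | CC(=O)[C@H](CC=C(C)C)C[C@]1(CC=C(C)C)C(=O)C([C@@H](CCO[Si](C)(C)C(C)(C)C)c2ccccc2)=C(O)C2=C1O[C@H](C)[C@@H](C)C2=O | intermediate
28 | lavandulyl compound, TBS ether | C=C(C)[C@H](CC=C(C)C)C[C@]1(CC=C(C)C)C(=O)C([C@@H](CCO[Si](C)(C)C(C)(C)C)c2ccccc2)=C(O)C2=C1O[C@H](C)[C@@H](C)C2=O | intermediate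
29 | primary alcohol | C=C(C)[C@H](CC=C(C)C)C[C@]1(CC=C(C)C)C(=O)C([C@@H](CCO)c2ccccc2)=C(O)C2=C1O[C@H](C)[C@@H](C)C2=O | intermediate
30 | aldehyde | C=C(C)[C@H](CC=C(C)C)C[C@]1(CC=C(C)C)C(=O)C([C@@H](CC=O)c2ccccc2)=C(O)C2=C1O[C@H](C)[C@@H](C)C2=O | intermediate
31 | CNP0150579.1 | C=C(C)[C@H](CC=C(C)C)C[C@]1(CC=C(C)C)C(=O)C([C@@H](CC(=O)O)c2ccccc2)=C(O)C2=C1O[C@H](C)[C@@H](C)C2=O | target

**Step count and risks**

Total step count: 20. Longest linear sequence: 16 steps (steps 1–9 and 14–20); the acid chloride branch (steps 10–13) has 4 steps.

Steps most likely to fail: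

Step 14. The catalyst may give poor facial control at C8 or in the enolate protonation, attack may compete through C6, or an uncatalysed background reaction may erode selectivity. The fallback sets out from 16 and returns at 27. Acid 22 is treated with MeLi (2 equiv, Et2O, −78 → 0 °C) to give the enone 6-methyl-3-methylidenehept-5-en-2-one F1. Phenol 16 is then added to F1 under the known conditions of alkylative dearomatisation of acylphloroglucinols by conjugate addition to α-substituted enones and enals (CsOH·H2O or LiHMDS, toluene, −40 °C, with a cinchonine-derived N-benzyl quaternary ammonium phase-transfer salt to bias the face of C8). This should give methyl ketone 27 directly. The CH centre arises by unselective protonation, so the diastereomers must be separated, and the wrong CH epimer can be recycled by mild base equilibration.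

Step 8. The acyl-deactivated, doubly ortho-flanked C6 may react slowly with the iminium ion, and a slow reaction would let uncatalysed addition lower the enantioselectivity. The fallback sets out from 12 and returns at 15. Phenol 12 is annulated with (Z)-2-bromo-3-phenylprop-2-enal under N-heterocyclic carbene catalysis (chiral aminoindanol-derived triazolium salt, K2CO3, toluene), the known α,β-unsaturated acyl azolium route from electron-rich phenols and naphthols to 4-aryl-3,4-dihydrocoumarins. This should give the (4S)-4-phenyl-3,4-dihydrocoumarin closed on O7, F2 (an O5-closed isomer would converge). LiBH4 (THF, 0 °C) then opens the aryl lactone reductively to diol 15.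

Step 17. The Lewis-acidic titanium reagent may cyclodehydrate the δ-keto enol to a 4H-pyran (loss of the CH centre), or methylenation may stall on the titanium-bound substrate. The fallback sets out from 27 and returns at 29 by Peterson olefination. Me3SiCH2MgCl with CeCl3 (THF, −78 °C, excess to allow for the acidic enol) should add to the methyl ketone to give the β-hydroxysilane F3. HF·pyridine then induces the anti-elimination to the isopropenyl group and removes the silyl ether in the same operation, giving alcohol 29.

**Further compounds**

F1 | step 14 | 6-methyl-3-methylidenehept-5-en-2-one | CC(=O)C(=C)CC=C(C)C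
F2 | step 8 | (4S)-4-phenyl-3,4-dihydrocoumarin lactone of 12 closed on O7 (2R,3R ring B, 5-OH free, 8-prenyl) | CC(C)=CCc1c3OC(=O)C[C@@H](c4ccccc4)c3c(O)c2c1O[C@H](C)[C@@H](C)C2=O
F3 | step 17 | β-hydroxysilane from 27, C(OH)(CH3)CH2SiMe3 on the CH centre (carbinol centre undefined) | C[Si](C)(C)CC(C)(O)[C@H](CC=C(C)C)C[C@]1(CC=C(C)C)C(=O)C([C@@H](CCO[Si](C)(C)C(C)(C)C)c2ccccc2)=C(O)C2=C1O[C@H](C)[C@@H](C)C2=O
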